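Monday's flask gains target 43.9 times faster in its first 15.0 min than between 60.0 min and 120 min. In this flask the solid electrophile dissolves and meets the nucleophile, each target sets free one acid, and free base stands by to take that acid up.

common to all: solid electrophile 0.10 M

|  | nucleophile | free base | temperature | remark | time |
|---|---|---|---|---|---|
| Monday's | 1.3 equiv | 0.80 equiv | 35 °C | the very flask that is asked about, followed so far |  |
| Wednesday's | 1.3 equiv | 0.80 equiv | 41 °C | run made earlier |  |
| flask | 1.30 equiv | 0.800 equiv | 35 °C |  | 2.5 h |

- Monday's (time / min: target / %): 15.0: 43.9; 30.0: 62.6; 50.0: 69.7; 60.0: 71.1; 80.0: 72.1; 90.0: 75.5; 120: 75.1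
- Wednesday's (time / min: target / %): 15.0: 53.6; 30.0: 68.7; 50.0: 72.9; 60.0: 73.5; 80.0: 78.3; 90.0: 78.6; 120: 79.7

(readings scatter by 1 percentage point)

1. target, in percent of the solid electrophile first charged, at 2.5 h
2. the remedy with the largest gain of target, or "none" below 2 percentage points (south-west / north-east / south / south-east / north / none)
3. target present, in percent of the solid electrophile first charged, after south
4. target present, in percent of the solid electrophile first charged, after north

- south-west: at 2.5 h take out 90% of the acid set free then present, then wait 5.0 h
- north-east: change nothing and wait 5.0 h more
- south: at 2.5 h add free base, 100% of the amount charged, then wait 5.0 h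
- south-east: at 2.5 h raise the temperature by 15 K, then wait 5.0 h
- north: at 2.5 h add free base, 50.0% of the amount charged, then wait 5.0 h

- additions bring no volume worth counting
- at the start none of the solid electrophile is in solution

That slowdown does not fit the charges. At Monday's last reading, one nucleophile per target leaves nucleophile at 54.9% of the solid electrophile charged and 24.9% of that solid unconverted, and a bimolecular step with those shares slows about 9.51 times. The count changes if the acid sits on the nucleophile. Each target then costs two nucleophiles, one reacted and one holding the acid, so the nucleophile charged pays for target up to the half-charge, the nucleophile charge divided by two: 65.0% of the solid electrophile charged.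

Monday's readings bend there, their gain per minute falling 3.51 times as target passes from 62.6% to 69.7%, and the half-charge lies below the 0.800 equiv of free base. By balance, target equals the half-charge, plus half the acid kept off the nucleophile, less half the free nucleophile.

Above the half-charge I see a creep, and Wednesday's is 1.55 times Monday's, a reading with wide scatter. Continuing Monday's creep gives me 77.1% at 2.5 h, and I rank heating first. The forecast gives 77% (74.5% to 79.5%) and picks south, with 96% (88% to 100%) after south and 93% (84% to 99%) after north: “Fresh base releases the reaction”.

The flask gives 78.6%, and the best remedy is south-east, gaining 21 percentage points. South reaches 91.1% and north 89.3%.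

    solid electrophile ⇌ electrophile, rate k1*(cs1 - [electrophile]) while solid is left; crystals form when [electrophile] > cs1 (solubility = 0.0610 M, k = 0.189 min⁻¹)
    nucleophile + acid set free ⇌ protonated nucleophile, settled at all times (K = 51700 L mol⁻¹, ΔH = −81.0 kJ mol⁻¹)
    acid set free + free base ⇌ salt of the base, settled at all times (K = 1000 L mol⁻¹, ΔH = −67.0 kJ mol⁻¹)
    electrophile + nucleophile → acid set free + target (k = 1.27 L mol⁻¹ min⁻¹, Ea = 59.0 kJ mol⁻¹)
    acid set free → by-product carried off (k = 0.0341 min⁻¹, Ea = 95.0 kJ mol⁻¹)
    (constants at 35 °C)

In the flask at 150 min, protonated nucleophile, the nucleophile's resting state, stands at 49.5% of the solid electrophile charged, the salt of the base at 27.2%, and 66% of the free base charged is still unbound. The balance on the half-charge gives 78.6% for this flask. A neighbouring flask charged with 3.20 equiv of free base has the same half-charge, 65.0%, but at the same time its salt of the base stands at 48.8% of the solid electrophile charged. The same balance gives 87.7%, and that flask stands at 87.7% target with 85% of its free base unbound.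

The numbers in the tables were generated by integration with made-up constants.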